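**Strategy.** The flavanonol C ring (O1–C2–C3–C4–C4a–C8a) is an α-ketol: C3–OH next to the C4 aryl ketone. It is disconnected to its ketol isomer, a 2-aryl-3-hydroxy-2,3-dihydrobenzofuran-3-carbaldehyde, whose five-membered ring lacks C3. A zinc-chelated α-ketol rearrangement shifts C2 from the carbinol carbon to the formyl carbon: in one operation the furan ring grows into the pyranone, the C4 ketone appears and C3 is set trans to the C2 aryl group, while C2 keeps its configuration. The precursor is made by enantioselective rhodium-carbenoid C–H insertion, enolate hydroxylation, Suzuki coupling with a (+)-pinoresinol boronate and ester semi-reduction.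

Key step: step 15

Remark: TBS = tert-butyldimethylsilyl; compounds 1, 4 and 14 are taken as purchased; the biaryl axis carries only two ortho oxygen substituents and is treated as freely rotating, so no axial configuration is set.

Step 1
Reactants: 1 3-bromo-4,5-dihydroxybenzaldehyde
Product: 2 3-bromo-4,5-bis(TBSO)benzaldehyde
Conditions: TBSCl (2.5 equiv), imidazole, DMF, rt
Reagents that add atoms: tert-butyldimethylsilyl chloride, CC(C)(C)[Si](C)(C)Cl
Why: Standard silylation of both catechol hydroxyls, chosen because silyl ethers offer no C–H bond to the later rhodium carbenoid and all fall together in one fluoride step at the end.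

Step 2
Reactants: 2 3-bromo-4,5-bis(TBSO)benzaldehyde
Product: 3 [3-bromo-4,5-bis(TBSO)phenyl]methanol
Conditions: NaBH4, THF/EtOH, 0 °C
Reagents that add atoms: none
Why: Chemoselective borohydride reduction of the aryl aldehyde to the benzylic alcohol, to which aryl silyl ethers and the aryl bromide are inert.

Step 3
Reactants: 4 (2,4,6-trimethoxyphenyl)acetic acid
Product: 6 4,6-dihydroxy-1-benzofuran-2(3H)-one, via (2,4,6-trihydroxyphenyl)acetic acid 5 (not isolated)
Conditions: BBr3 (4.5 equiv), CH2Cl2, −78 °C → rt; H2O; then TsOH (cat.), MeCN/toluene, reflux (Dean–Stark)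
Reagents that add atoms: none
Why: BBr3 ether cleavage frees the three phenols and acid-catalysed lactonisation of the ortho-hydroxyphenylacetic acid then ties up one of the two equivalent ortho oxygens, which desymmetrises the phloroglucinol ring.

Step 4
Reactants: 6 4,6-dihydroxy-1-benzofuran-2(3H)-one
Product: 7 4,6-bis(TBSO)-1-benzofuran-2(3H)-one
Conditions: TBSOTf (2.3 equiv), 2,6-lutidine, CH2Cl2, −78 → 0 °C
Reagents that add atoms: tert-butyldimethylsilyl trifluoromethanesulfonate, CC(C)(C)[Si](C)(C)OS(=O)(=O)C(F)(F)F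
Why: Silylation of the two free phenols with a non-nucleophilic base, which avoids the opening of the reactive aryl lactone that imidazole or DMAP could cause.

Step 5
Reactants: 7 4,6-bis(TBSO)-1-benzofuran-2(3H)-one
Product: 8 methyl [2-hydroxy-4,6-bis(TBSO)phenyl]acetate
Conditions: MeOH/CH2Cl2, CSA (10 mol %), rt; NaHCO3
Reagents that add atoms: methanol, CO
Why: Acid-catalysed methanolysis (transesterification) of the strained aryl lactone releases exactly one ortho phenol, and aryl TBS ethers should tolerate catalytic sulfonic acid in methanol at room temperature.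

Step 6
Reactants: 8 methyl [2-hydroxy-4,6-bis(TBSO)phenyl]acetate; 3 [3-bromo-4,5-bis(TBSO)phenyl]methanol
Product: 9 methyl [2-{[3-bromo-4,5-bis(TBSO)phenyl]methoxy}-4,6-bis(TBSO)phenyl]acetate
Conditions: PPh3, DIAD, THF, 0 °C → rt
Reagents that add atoms: none
Why: Mitsunobu etherification of the phenol with the primary benzylic alcohol proceeds under neutral conditions that spare the silyl ethers and forestall relactonisation.

Step 7
Reactants: 9 methyl [2-{[3-bromo-4,5-bis(TBSO)phenyl]methoxy}-4,6-bis(TBSO)phenyl]acetate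
Product: 10 methyl diazo[2-{[3-bromo-4,5-bis(TBSO)phenyl]methoxy}-4,6-bis(TBSO)phenyl]acetate
Conditions: p-ABSA (1.3 equiv), DBU, MeCN, 0 °C → rt
Reagents that add atoms: 4-acetamidobenzenesulfonyl azide, CC(=O)Nc1ccc(cc1)S(=O)(=O)N=[N+]=[N-]
Why: Regitz diazo transfer to the benzylic CH2 of the arylacetate gives the donor/acceptor diazo ester.

Step 8
Reactants: 10 methyl diazo[2-{[3-bromo-4,5-bis(TBSO)phenyl]methoxy}-4,6-bis(TBSO)phenyl]acetate
Product: 11 methyl (2S,3R)-2-[3-bromo-4,5-bis(TBSO)phenyl]-4,6-bis(TBSO)-2,3-dihydro-1-benzofuran-3-carboxylate (2,3-cis)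
Conditions: Rh2(PTTL)4 (1 mol %), toluene, −60 → −20 °C
Reagents that add atoms: none
Why: Enantioselective intramolecular 1,5-C–H insertion of the rhodium donor/acceptor carbenoid into the electron-rich benzylic ether C–H bond (Davies–Hashimoto dihydrobenzofuran synthesis) closes the five-membered ring; the chiral carboxylate ligands set C2 (the catalyst antipode is chosen for the 2S,3R series), the cis ester is the kinetic product, and C3 is irrelevant because it is planarised in step 9.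

Step 9
Reactants: 11 methyl (2S,3R)-2-[3-bromo-4,5-bis(TBSO)phenyl]-4,6-bis(TBSO)-2,3-dihydro-1-benzofuran-3-carboxylate
Product: 13 methyl (2R,3S)-2-[3-bromo-4,5-bis(TBSO)phenyl]-3-hydroxy-4,6-bis(TBSO)-2,3-dihydro-1-benzofuran-3-carboxylate, via potassium enolate 12 (not isolated)
Conditions: KHMDS, THF, −78 °C; then 2-(phenylsulfonyl)-3-phenyloxaziridine, −78 °C; NH4Cl
Reagents that add atoms: 2-(phenylsulfonyl)-3-phenyloxaziridine (Davis reagent), O=S(=O)(c1ccccc1)N1OC1c1ccccc1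
Why: Davis enolate hydroxylation, in which the oxaziridine should attack the planar ester enolate on the face opposite the C2 aryl group, so that the new hydroxyl is trans and the ester (the future formyl group) cis to the aryl group; the change of the C2 descriptor from S to R is only a CIP priority switch.

Step 10
Reactants: 14 (+)-pinoresinol
Product: 15 (+)-5-iodopinoresinol (iodine ortho to the hydroxyl of one guaiacyl ring)
Conditions: NIS (1.0 equiv), DMF, 0 °C, dark
Reagents that add atoms: N-iodosuccinimide, O=C1CCC(=O)N1I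
Why: Electrophilic aromatic iodination at C5, the only free position ortho or para to the phenol OH; the C2-symmetric diphenol is desymmetrised statistically and unreacted pinoresinol is recycled.

Step 11
Reactants: 15 (+)-5-iodopinoresinol
Product: 16 5-iodopinoresinol 4,4'-bis(TBS) ether
Conditions: TBSCl (3 equiv), imidazole, DMF, 40 °C
Reagents that add atoms: tert-butyldimethylsilyl chloride, CC(C)(C)[Si](C)(C)Cl
Why: Silylation of both phenols, so that the lignan carries the same fluoride-labile protection as the other fragment and its benzylic ethers are less prone to ionise.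

Step 12
Reactants: 16 5-iodopinoresinol 4,4'-bis(TBS) ether
Product: 17 pinoresinol 4,4'-bis(TBS) ether 5-(pinacol boronate)
Conditions: B2pin2, Pd(dppf)Cl2 (5 mol %), KOAc, 1,4-dioxane, 80 °C
Reagents that add atoms: bis(pinacolato)diboron, CC1(C)OB(OC1(C)C)B1OC(C)(C)C(C)(C)O1
Why: Miyaura borylation of the aryl iodide, to which the furofuran and the silyl ethers are inert.

Step 13
Reactants: 17 pinoresinol 4,4'-bis(TBS) ether 5-(pinacol boronate); 13 methyl (2R,3S)-2-[3-bromo-4,5-bis(TBSO)phenyl]-3-hydroxy-4,6-bis(TBSO)-2,3-dihydro-1-benzofuran-3-carboxylate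
Product: 18 methyl (2R,3S)-2-{3,4-bis(TBSO)-5-[4,4'-di-O-TBS-(+)-pinoresinol-5-yl]phenyl}-3-hydroxy-4,6-bis(TBSO)-2,3-dihydro-1-benzofuran-3-carboxylate
Conditions: Pd(OAc)2 (5 mol %), SPhos (10 mol %), K3PO4, toluene/H2O (10:1), 70 °C
Reagents that add atoms: none
Why: Suzuki–Miyaura coupling forms the biaryl bond; SPhos should cope with the ortho silyloxy group on each partner, and the quaternary hydroxy ester has no epimerisable centre.

Step 14
Reactants: 18 biaryl hydroxy ester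
Product: 19 (2R,3S)-2-{3,4-bis(TBSO)-5-[4,4'-di-O-TBS-(+)-pinoresinol-5-yl]phenyl}-3-hydroxy-4,6-bis(TBSO)-2,3-dihydro-1-benzofuran-3-carbaldehyde
Conditions: DIBAL-H (3 equiv), CH2Cl2, −78 °C; MeOH, then aq. Rochelle salt
Reagents that add atoms: none
Why: DIBAL-H semi-reduction of the ester to the aldehyde, in which the aluminium alkoxide of the neighbouring tertiary hydroxyl should chelate and hold the tetrahedral intermediate until work-up.

Step 15
Reactants: 19 biaryl hydroxy aldehyde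
Product: 20 (2R,3R)-2-{3,4-bis(TBSO)-5-[4,4'-di-O-TBS-(+)-pinoresinol-5-yl]phenyl}-3-hydroxy-5,7-bis(TBSO)-2,3-dihydro-4H-chromen-4-one
Conditions: Zn(OTf)2 (20 mol %), 4 Å MS, CH2Cl2, 0 °C → rt
Reagents that add atoms: none
Why: Zn(II) chelates the tertiary hydroxyl and the formyl oxygen of 19, and in this push–pull complex C2 shifts with its bonding pair from the carbinol carbon to the formyl carbon while the carbinol carbon becomes the C4 ketone (α-ketol, i.e. acyloin, rearrangement). The closest known reactions are the ring-expanding ketol shift of 1-hydroxycycloalkanecarbaldehydes to 2-hydroxycycloalkanones and the D-homoannulation of 17-hydroxy-20-keto steroids. No ring is closed by cyclisation: the five-membered O1–C2–C3–C3a–C7a ring of 19 is enlarged by a suprafacial [1,2]-shift that inserts the former formyl carbon between C2 and the carbinol carbon, giving the six-membered O1–C2–C3–C4–C4a–C8a ring. C2 migrates with retention, and the new C3 centre is fixed by the chelate: the formyl group lies on the face of the C2 aryl group and its oxygen is held syn to the hydroxyl, so C2 can reach only the face that places 3-OH trans to the aryl group (2R,3R). The step needs migration of C2 and not of the aryl carbon C3a; migration of C2 leaves the emerging carbonyl conjugated with the trioxygenated A ring, and since ketol shifts are reversible the aryl ketone 20 should be the thermodynamic sink. A mild, catalytic, chelating Lewis acid is chosen so that the benzylic C–O bonds at C2 and in the furofuran do not ionise.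

Step 16
Reactants: 20 hexa-O-TBS flavanonol–lignan
Product: 21 CNP0226398.1
Conditions: HF·pyridine, pyridine/THF, 0 °C → rt, Ar
Reagents that add atoms: none
Why: Fluoride cleavage of all six aryl silyl ethers under buffered conditions, which avoid both acid (furofuran epimerisation) and strong base (C-ring opening of the flavanonol).

**Compound list**

1 | 3-bromo-4,5-dihydroxybenzaldehyde | O=Cc1cc(O)c(O)c(Br)c1 | starting material
2 | 3-bromo-4,5-bis(TBSO)benzaldehyde | O=Cc1cc(O[Si](C)(C)C(C)(C)C)c(O[Si](C)(C)C(C)(C)C)c(Br)c1 | intermediate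
3 | [3-bromo-4,5-bis(TBSO)phenyl]methanol | OCc1cc(O[Si](C)(C)C(C)(C)C)c(O[Si](C)(C)C(C)(C)C)c(Br)c1 | intermediate
4 | (2,4,6-trimethoxyphenyl)acetic acid | COc1cc(OC)c(CC(=O)O)c(OC)c1 | starting material
5 | (2,4,6-trihydroxyphenyl)acetic acid (not isolated) | OC(=O)Cc1c(O)cc(O)cc1O | intermediate
6 | 4,6-dihydroxy-1-benzofuran-2(3H)-one | O=C1Cc2c(O)cc(O)cc2O1 | intermediate
7 | 4,6-bis(TBSO)-1-benzofuran-2(3H)-one | O=C1Cc2c(O[Si](C)(C)C(C)(C)C)cc(O[Si](C)(C)C(C)(C)C)cc2O1 | intermediate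
8 | methyl [2-hydroxy-4,6-bis(TBSO)phenyl]acetate | COC(=O)Cc1c(O)cc(O[Si](C)(C)C(C)(C)C)cc1O[Si](C)(C)C(C)(C)C | intermediate
9 | methyl [2-{[3-bromo-4,5-bis(TBSO)phenyl]methoxy}-4,6-bis(TBSO)phenyl]acetate | COC(=O)Cc1c(OCc2cc(O[Si](C)(C)C(C)(C)C)c(O[Si](C)(C)C(C)(C)C)c(Br)c2)cc(O[Si](C)(C)C(C)(C)C)cc1O[Si](C)(C)C(C)(C)C | intermediate
10 | methyl diazo[2-{[3-bromo-4,5-bis(TBSO)phenyl]methoxy}-4,6-bis(TBSO)phenyl]acetate | COC(=O)C(=[N+]=[N-])c1c(OCc2cc(O[Si](C)(C)C(C)(C)C)c(O[Si](C)(C)C(C)(C)C)c(Br)c2)cc(O[Si](C)(C)C(C)(C)C)cc1O[Si](C)(C)C(C)(C)C | intermediate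
11 | methyl (2S,3R)-2-[3-bromo-4,5-bis(TBSO)phenyl]-4,6-bis(TBSO)-2,3-dihydro-1-benzofuran-3-carboxylate (2,3-cis) | COC(=O)[C@H]1[C@@H](c2cc(O[Si](C)(C)C(C)(C)C)c(O[Si](C)(C)C(C)(C)C)c(Br)c2)Oc2cc(O[Si](C)(C)C(C)(C)C)cc(O[Si](C)(C)C(C)(C)C)c21 | intermediate
12 | potassium ester enolate of 11 (C3 planar, C2 as in 11; not isolated) | COC([O-])=C1c2c(O[Si](C)(C)C(C)(C)C)cc(O[Si](C)(C)C(C)(C)C)cc2O[C@@H]1c1cc(O[Si](C)(C)C(C)(C)C)c(O[Si](C)(C)C(C)(C)C)c(Br)c1.[K+] | intermediate
13 | methyl (2R,3S)-2-[3-bromo-4,5-bis(TBSO)phenyl]-3-hydroxy-4,6-bis(TBSO)-2,3-dihydro-1-benzofuran-3-carboxylate (3-OH trans to the 2-aryl group) | COC(=O)[C@@]1(O)[C@@H](c2cc(O[Si](C)(C)C(C)(C)C)c(O[Si](C)(C)C(C)(C)C)c(Br)c2)Oc2cc(O[Si](C)(C)C(C)(C)C)cc(O[Si](C)(C)C(C)(C)C)c21 | intermediate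
14 | (+)-pinoresinol, (1S,3aR,4S,6aR)-1,4-bis(4-hydroxy-3-methoxyphenyl)tetrahydro-1H,3H-furo[3,4-c]furan | COc1cc([C@H]2OC[C@H]3[C@@H]2CO[C@@H]3c2ccc(O)c(OC)c2)ccc1O | starting material
15 | (+)-5-iodopinoresinol | COc1cc([C@H]2OC[C@H]3[C@@H]2CO[C@@H]3c2cc(OC)c(O)c(I)c2)ccc1O | intermediate
16 | 5-iodopinoresinol 4,4'-bis(TBS) ether | COc1cc([C@H]2OC[C@H]3[C@@H]2CO[C@@H]3c2cc(OC)c(O[Si](C)(C)C(C)(C)C)c(I)c2)ccc1O[Si](C)(C)C(C)(C)C | intermediate
17 | pinoresinol 4,4'-bis(TBS) ether 5-(pinacol boronate) | COc1cc([C@H]2OC[C@H]3[C@@H]2CO[C@@H]3c2cc(OC)c(O[Si](C)(C)C(C)(C)C)c(B4OC(C)(C)C(C)(C)O4)c2)ccc1O[Si](C)(C)C(C)(C)C | intermediate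
18 | methyl (2R,3S)-2-{3,4-bis(TBSO)-5-[4,4'-di-O-TBS-(+)-pinoresinol-5-yl]phenyl}-3-hydroxy-4,6-bis(TBSO)-2,3-dihydro-1-benzofuran-3-carboxylate | COc1cc([C@H]2OC[C@H]3[C@@H]2CO[C@@H]3c2cc(OC)c(O[Si](C)(C)C(C)(C)C)c(-c3cc([C@H]4Oc5cc(O[Si](C)(C)C(C)(C)C)cc(O[Si](C)(C)C(C)(C)C)c5[C@@]4(O)C(=O)OC)cc(O[Si](C)(C)C(C)(C)C)c3O[Si](C)(C)C(C)(C)C)c2)ccc1O[Si](C)(C)C(C)(C)C | intermediate
19 | (2R,3S)-2-{3,4-bis(TBSO)-5-[4,4'-di-O-TBS-(+)-pinoresinol-5-yl]phenyl}-3-hydroxy-4,6-bis(TBSO)-2,3-dihydro-1-benzofuran-3-carbaldehyde | COc1cc([C@H]2OC[C@H]3[C@@H]2CO[C@@H]3c2cc(OC)c(O[Si](C)(C)C(C)(C)C)c(-c3cc([C@H]4Oc5cc(O[Si](C)(C)C(C)(C)C)cc(O[Si](C)(C)C(C)(C)C)c5[C@@]4(O)C=O)cc(O[Si](C)(C)C(C)(C)C)c3O[Si](C)(C)C(C)(C)C)c2)ccc1O[Si](C)(C)C(C)(C)C | intermediate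
20 | (2R,3R)-2-{3,4-bis(TBSO)-5-[4,4'-di-O-TBS-(+)-pinoresinol-5-yl]phenyl}-3-hydroxy-5,7-bis(TBSO)-2,3-dihydro-4H-chromen-4-one | COc1cc([C@H]2OC[C@H]3[C@@H]2CO[C@@H]3c2cc(OC)c(O[Si](C)(C)C(C)(C)C)c(-c3cc([C@H]4Oc5cc(O[Si](C)(C)C(C)(C)C)cc(O[Si](C)(C)C(C)(C)C)c5C(=O)[C@@H]4O)cc(O[Si](C)(C)C(C)(C)C)c3O[Si](C)(C)C(C)(C)C)c2)ccc1O[Si](C)(C)C(C)(C)C | intermediate
21 | CNP0226398.1, (2R,3R)-2-{3,4-dihydroxy-5-[(+)-pinoresinol-5-yl]phenyl}-3,5,7-trihydroxy-2,3-dihydro-4H-chromen-4-one | COc1cc([C@H]2OC[C@H]3[C@@H]2CO[C@@H]3c2cc(OC)c(O)c(-c3cc([C@H]4Oc5cc(O)cc(O)c5C(=O)[C@@H]4O)cc(O)c3O)c2)ccc1O | target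

**Step count.** 16 steps in total. The longest linear sequence is 11 steps (4 → 6 → 7 → 8 → 9 → 10 → 11 → 13 → 18 → 19 → 20 → 21; steps 3–9 and 13–16).

**Steps most likely to fail**

Step 15 (key step). The aryl carbon C3a may shift in competition with C2, and a slow shift leaves time for Lewis-acid ionisation of the benzylic C–O bonds of the furofuran, which would epimerise the lignan. The fallback moves the ring expansion ahead of the fragment union, so that it can be driven under forcing, equilibrating conditions on a substrate that carries no lignan. It sets out from 13. DIBAL-H (CH2Cl2, −78 °C) would give (2R,3S)-2-[3-bromo-4,5-bis(TBSO)phenyl]-3-hydroxy-4,6-bis(TBSO)-2,3-dihydro-1-benzofuran-3-carbaldehyde F1. This is equilibrated with Al(OtBu)3 in toluene at 60–80 °C (classical aluminium alkoxide ketol shift under thermodynamic control) to (2R,3R)-2-[3-bromo-4,5-bis(TBSO)phenyl]-3-hydroxy-5,7-bis(TBSO)-2,3-dihydro-4H-chromen-4-one F2. Suzuki coupling of F2 with boronate 17 (SPhos Pd G3, K3PO4, THF/H2O, 40 °C) comes back to the route at 20.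

Step 8. Enantioinduction or conversion may be poor, because the carbenoid carbon is flanked by two ortho oxygen substituents that twist the donor aryl group out of conjugation, and carbene dimerisation may then compete. The fallback gives up catalyst control for resolution. It sets out from 10. Rh2(OAc)4 (CH2Cl2, rt) should give the racemic cis ester, that is 11 together with its enantiomer methyl (2R,3S)-2-[3-bromo-4,5-bis(TBSO)phenyl]-4,6-bis(TBSO)-2,3-dihydro-1-benzofuran-3-carboxylate F3. Preparative chromatography on a chiral stationary phase (SFC) separates the two, and the route is rejoined at 11.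

Step 14. The ester may be over-reduced to the 1,2-diol, or the aluminium hemiacetal may collapse before work-up. The fallback is a two-step redox detour that sets out from 18. LiBH4 (THF, 0 °C → rt) reduces the ester fully to (2R,3R)-2-{3,4-bis(TBSO)-5-[4,4'-di-O-TBS-(+)-pinoresinol-5-yl]phenyl}-3-(hydroxymethyl)-4,6-bis(TBSO)-2,3-dihydro-1-benzofuran-3-ol F4. TEMPO/PhI(OAc)2 (CH2Cl2, rt) then oxidises only the primary alcohol, and the route is rejoined at 19.

**Further compounds**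

F1 | step 15 | (2R,3S)-2-[3-bromo-4,5-bis(TBSO)phenyl]-3-hydroxy-4,6-bis(TBSO)-2,3-dihydro-1-benzofuran-3-carbaldehyde | O=C[C@@]1(O)[C@@H](c2cc(O[Si](C)(C)C(C)(C)C)c(O[Si](C)(C)C(C)(C)C)c(Br)c2)Oc2cc(O[Si](C)(C)C(C)(C)C)cc(O[Si](C)(C)C(C)(C)C)c21
F2 | step 15 | (2R,3R)-2-[3-bromo-4,5-bis(TBSO)phenyl]-3-hydroxy-5,7-bis(TBSO)-2,3-dihydro-4H-chromen-4-one | Brc1cc(cc(O[Si](C)(C)C(C)(C)C)c1O[Si](C)(C)C(C)(C)C)[C@H]2Oc3cc(O[Si](C)(C)C(C)(C)C)cc(O[Si](C)(C)C(C)(C)C)c3C(=O)[C@@H]2O
F3 | step 8 | methyl (2R,3S)-2-[3-bromo-4,5-bis(TBSO)phenyl]-4,6-bis(TBSO)-2,3-dihydro-1-benzofuran-3-carboxylate (enantiomer of 11) | COC(=O)[C@@H]1[C@H](c2cc(O[Si](C)(C)C(C)(C)C)c(O[Si](C)(C)C(C)(C)C)c(Br)c2)Oc2cc(O[Si](C)(C)C(C)(C)C)cc(O[Si](C)(C)C(C)(C)C)c21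
F4 | step 14 | (2R,3R)-2-{3,4-bis(TBSO)-5-[4,4'-di-O-TBS-(+)-pinoresinol-5-yl]phenyl}-3-(hydroxymethyl)-4,6-bis(TBSO)-2,3-dihydro-1-benzofuran-3-ol | COc1cc([C@H]2OC[C@H]3[C@@H]2CO[C@@H]3c2cc(OC)c(O[Si](C)(C)C(C)(C)C)c(-c3cc([C@H]4Oc5cc(O[Si](C)(C)C(C)(C)C)cc(O[Si](C)(C)C(C)(C)C)c5[C@@]4(O)CO)cc(O[Si](C)(C)C(C)(C)C)c3O[Si](C)(C)C(C)(C)C)c2)ccc1O[Si](C)(C)C(C)(C)C
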